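**Strategy.** The target is cut at the aryl–CH2 bond into a 6-metallated luteolin tetrabenzyl ether and the aldehyde (1S,2S)-2-(benzyloxy)-2,6,6-trimethylcyclohexane-1-carbaldehyde. The cyclohexane ring is made by contraction of a cycloheptane: in a trans-2-hydroxy mesylate, the ring carbon carrying the methyl and the protected tertiary oxygen migrates from the carbinol carbon to the mesylate carbon. This exploits the C2(OH)Me–C1H(CH2Ar)–C6Me2 triad of the cyclohexane ring: the CH centre is set by inversion, the tertiary carbinol migrates with retention, and the extruded carbon becomes the CHO that later forms the ArCH2 link. The cycloheptane comes from 2,2,6-trimethylcyclohexanone by one-carbon ring expansion, CBS reduction and anti dihydroxylation.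

Key step: step 9

Remark: in the CBS reduction (step 4) the quaternary C7 is assumed to act as the large group, as in other α,α-dialkyl ketones; if the sense were the opposite, the enantiomeric catalyst would be used.

**Step 1**
Reactants: 1 2,2,6-trimethylcyclohexan-1-one (racemic)
Product: 2 trimethyl[(2,6,6-trimethylcyclohex-1-en-1-yl)oxy]silane
Conditions: LDA, THF, −78 → 0 °C; TMSCl, −78 °C → rt
Reagents that add atoms: chlorotrimethylsilane, C[Si](C)(C)Cl
Why: The only α-hydrogen is removed and the enolate is O-silylated (silyl enol ether formation); the stereocentre of 1 is erased.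

**Step 2**
Reactants: 2 trimethyl[(2,6,6-trimethylcyclohex-1-en-1-yl)oxy]silane
Product: 3 trimethyl[(2,2,6-trimethylbicyclo[4.1.0]heptan-1-yl)oxy]silane (racemic, cis-fused)
Conditions: Et2Zn, CH2I2, CH2Cl2, 0 °C → rt
Reagents that add atoms: diiodomethane, ICI
Why: Simmons–Smith cyclopropanation (Et2Zn variant) of the electron-rich enol ether; cis fusion is the only possibility and both centres are erased in the next step.

**Step 3**
Reactants: 3 trimethyl[(2,2,6-trimethylbicyclo[4.1.0]heptan-1-yl)oxy]silane
Product: 5 3,7,7-trimethylcyclohept-2-en-1-one, via β-chloro ketone 4 (not isolated)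
Conditions: FeCl3, DMF, 0 °C → rt; then NaOAc, MeOH, reflux
Reagents that add atoms: none
Why: One-carbon ring expansion by oxidative opening of a siloxycyclopropane: FeCl3 oxidises by single-electron transfer, the internal cyclopropane bond cleaves to the tertiary radical, chlorine transfer gives 4, and acetate eliminates HCl (E1cB) to the conjugated enone.

**Step 4**
Reactants: 5 3,7,7-trimethylcyclohept-2-en-1-one
Product: 6 (1R)-3,7,7-trimethylcyclohept-2-en-1-ol
Conditions: (S)-Me-CBS (20 mol%), BH3·SMe2, THF, −30 °C
Reagents that add atoms: none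
Why: Corey–Bakshi–Shibata reduction (1,2-selective); hydride is delivered to the carbonyl face that keeps the quaternary C7 away from the catalyst, which should give the (R)-carbinol.

**Step 5**
Reactants: 6 (1R)-3,7,7-trimethylcyclohept-2-en-1-ol
Product: 7 (1S,2R,3S)-1,4,4-trimethylcycloheptane-1,2,3-triol
Conditions: OsO4 (2 mol%), NMO, acetone/H2O, rt
Reagents that add atoms: N-methylmorpholine N-oxide, C[N+]1([O-])CCOCC1; water, O
Why: Upjohn dihydroxylation; syn addition on the alkene face anti to the allylic hydroxyl (the empirical rule for osmylation of allylic alcohols) should set C1 and C2, both new hydroxyls trans to the C3–OH.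

**Step 6**
Reactants: 7 (1S,2R,3S)-1,4,4-trimethylcycloheptane-1,2,3-triol
Product: 8 1,2-O-benzylidene acetal of 7 (cis-fused 2-phenyl-1,3-dioxolane on O1/O2, C3–OH free, both epimers at the acetal carbon)
Conditions: PhCH(OMe)2, CSA (cat.), CH2Cl2, rt
Reagents that add atoms: benzaldehyde dimethyl acetal, COC(OC)c1ccccc1
Why: Acid-catalysed transacetalisation under thermodynamic control; the cis-vicinal tertiary/secondary diol should give the cis-fused dioxolane in preference to a trans-fused one, and the configuration at the acetal carbon is of no consequence.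

**Step 7**
Reactants: 8 1,2-O-benzylidene acetal of 7
Product: 9 methanesulfonate of 8 (mesylate on the former C3–OH)
Conditions: MsCl, Et3N, DMAP (cat.), CH2Cl2, 0 °C
Reagents that add atoms: methanesulfonyl chloride, CS(=O)(=O)Cl
Why: O-Sulfonylation via sulfene, which tolerates the neopentyl-type secondary alcohol; the C–O bond is untouched, so configuration is retained.

**Step 8**
Reactants: 9 methanesulfonate of 8
Product: 10 (1S,2R,3S)-3-(benzyloxy)-2-hydroxy-3,7,7-trimethylcycloheptyl methanesulfonate
Conditions: BH3·THF, TMSOTf (cat.), CH2Cl2, 0 °C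
Reagents that add atoms: none
Why: Regioselective reductive opening of a benzylidene acetal: the Lewis acid binds the less hindered secondary oxygen, that C–O bond breaks and hydride reduces the oxocarbenium ion on the tertiary oxygen. This should leave the benzyl group on the tertiary oxygen and free the C2–OH; the boron alkoxide is too weak a donor to start the 1,2-shift early.

**Step 9**
Reactants: 10 (1S,2R,3S)-3-(benzyloxy)-2-hydroxy-3,7,7-trimethylcycloheptyl methanesulfonate
Product: 12 (1S,2S)-2-(benzyloxy)-2,6,6-trimethylcyclohexane-1-carbaldehyde, via diethylaluminium alkoxide 11 (not isolated)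
Conditions: Et3Al (3 equiv), CH2Cl2, −78 → −20 °C; Rochelle salt work-up
Reagents that add atoms: none
Why: Et3Al turns the C2–OH into the aluminium alkoxide 11 and, as Lewis acid, loosens the mesylate; the ring bond C2–C3, antiperiplanar to C1–OMs in the diequatorial ground-state conformer, shifts from C2 to C1 while C2 becomes the aldehyde carbon (organoaluminium-promoted pinacol-type, i.e. semipinacol, rearrangement of a β-mesyloxy alcohol, run here as a ring contraction). The six-membered ring is closed by this suprafacial 1,2-alkyl shift (C3 to C1), not by a polar cyclisation, so the seven-membered ring loses C2 as the exocyclic CHO. The new CH stereocentre (C1 of 12) arises by inversion at the mesylate carbon and the migrating tertiary carbon keeps its configuration, which gives the trans relation of OBn and CHO. The step needs ring-bond migration to beat hydride shift, epoxide closure and Grob fragmentation. The carbinol H is syn to the mesylate and cannot migrate; the diaxial conformer needed for epoxide closure suffers a syn-diaxial OMs/CH3 contact and the aluminium alkoxide is a poor nucleophile at the neopentyl-type centre. The benzyl ether on the tertiary oxygen removes the alkoxide that a Grob fragmentation (which would racemise through an achiral keto aldehyde) would need.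

**Step 10**
Reactants: 13 luteolin, 2-(3,4-dihydroxyphenyl)-5,7-dihydroxy-4H-chromen-4-one
Product: 14 7-(benzyloxy)-2-[3,4-bis(benzyloxy)phenyl]-5-hydroxy-4H-chromen-4-one
Conditions: BnBr (3.3 equiv), K2CO3, DMF, rt
Reagents that add atoms: benzyl bromide, BrCc1ccccc1
Why: Williamson etherification; the 5-OH, hydrogen-bonded to the C4 carbonyl, is the least acidic and least nucleophilic and should stay free.

**Step 11**
Reactants: 14 7-(benzyloxy)-2-[3,4-bis(benzyloxy)phenyl]-5-hydroxy-4H-chromen-4-one
Product: 15 7-(benzyloxy)-2-[3,4-bis(benzyloxy)phenyl]-5-hydroxy-6-iodo-4H-chromen-4-one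
Conditions: BnMe3N·ICl2, CaCO3, CH2Cl2/MeOH, rt
Reagents that add atoms: benzyltrimethylammonium dichloroiodate, C[N+](C)(C)Cc1ccccc1.Cl[I-]Cl
Why: Electrophilic aromatic iodination; with the 5-OH free and O7 alkylated, attack should go ortho to the chelated phenol at C6 (C8 is attacked when O5 is alkylated), and the B-ring ethers are less activated.

**Step 12**
Reactants: 15 7-(benzyloxy)-2-[3,4-bis(benzyloxy)phenyl]-5-hydroxy-6-iodo-4H-chromen-4-one
Product: 16 5,7-bis(benzyloxy)-2-[3,4-bis(benzyloxy)phenyl]-6-iodo-4H-chromen-4-one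
Conditions: BnBr, K2CO3, DMF, 60 °C
Reagents that add atoms: benzyl bromide, BrCc1ccccc1
Why: Williamson etherification of the chelated 5-OH under more forcing conditions removes the acidic proton before metalation.

**Step 13**
Reactants: 16 5,7-bis(benzyloxy)-2-[3,4-bis(benzyloxy)phenyl]-6-iodo-4H-chromen-4-one; 12 (1S,2S)-2-(benzyloxy)-2,6,6-trimethylcyclohexane-1-carbaldehyde
Product: 18 5,7-bis(benzyloxy)-6-{[(1R,2S)-2-(benzyloxy)-2,6,6-trimethylcyclohexyl](hydroxy)methyl}-2-[3,4-bis(benzyloxy)phenyl]-4H-chromen-4-one (both carbinol epimers; the ring descriptor changes only by priority), via arylmagnesium chloride 17 (not isolated)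
Conditions: i-PrMgCl·LiCl, THF, −40 °C; then 12, LaCl3·2LiCl, −40 → 0 °C
Reagents that add atoms: none
Why: Iodine–magnesium exchange at low temperature, which the vinylogous-ester carbonyl of the chromone should tolerate, then lanthanum-promoted 1,2-addition to the hindered, scarcely enolisable aldehyde; the new carbinol centre forms unselectively and is removed in step 14.

**Step 14**
Reactants: 18 the carbinol from step 13
Product: 19 2-(3,4-dihydroxyphenyl)-5,7-dihydroxy-6-{[(1S,2S)-2-hydroxy-2,6,6-trimethylcyclohexyl]methyl}-4H-chromen-4-one (target)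
Conditions: H2 (1 atm), Pd(OH)2/C, EtOAc/MeOH, rt
Reagents that add atoms: none
Why: Heterogeneous hydrogenolysis cleaves the five benzyl ethers (four aryl, one tertiary alkyl); the benzylic C–OH, then flanked by two free phenols, should be hydrogenolysed via loss of water to an o-quinone methide that is hydrogenated. No stereocentre is touched and acid is avoided, so the tertiary alcohol does not cyclise onto a phenol.

**Compound list**
1 | 2,2,6-trimethylcyclohexan-1-one (racemic) | CC1CCCC(C)(C)C1=O | starting material
2 | trimethyl[(2,6,6-trimethylcyclohex-1-en-1-yl)oxy]silane | CC1=C(O[Si](C)(C)C)C(C)(C)CCC1 | intermediate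
3 | trimethyl[(2,2,6-trimethylbicyclo[4.1.0]heptan-1-yl)oxy]silane (racemic, cis-fused) | C[Si](C)(C)OC12CC1(C)CCCC2(C)C | intermediate
4 | 3-chloro-3,7,7-trimethylcycloheptan-1-one (racemic) | CC1(Cl)CCCC(C)(C)C(=O)C1 | intermediate (not isolated)
5 | 3,7,7-trimethylcyclohept-2-en-1-one | CC1=CC(=O)C(C)(C)CCC1 | intermediate
6 | (1R)-3,7,7-trimethylcyclohept-2-en-1-ol | CC1=C[C@@H](O)C(C)(C)CCC1 | intermediate
7 | (1S,2R,3S)-1,4,4-trimethylcycloheptane-1,2,3-triol | CC1(C)CCC[C@](C)(O)[C@H](O)[C@H]1O | intermediate
8 | 1,2-O-benzylidene acetal of 7 (C3–OH free, both acetal epimers) | CC1(C)CCC[C@]2(C)OC(c3ccccc3)O[C@@H]2[C@H]1O | intermediate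
9 | methanesulfonate of 8 | CC1(C)CCC[C@]2(C)OC(c3ccccc3)O[C@@H]2[C@H]1OS(C)(=O)=O | intermediate
10 | (1S,2R,3S)-3-(benzyloxy)-2-hydroxy-3,7,7-trimethylcycloheptyl methanesulfonate | CC1(C)CCC[C@](C)(OCc2ccccc2)[C@H](O)[C@H]1OS(C)(=O)=O | intermediate
11 | O-diethylaluminium alkoxide of 10 | CC1(C)CCC[C@](C)(OCc2ccccc2)[C@H](O[Al](CC)CC)[C@H]1OS(C)(=O)=O | intermediate (not isolated)
12 | (1S,2S)-2-(benzyloxy)-2,6,6-trimethylcyclohexane-1-carbaldehyde | CC1(C)CCC[C@](C)(OCc2ccccc2)[C@H]1C=O | intermediate
13 | luteolin | O=c1cc(-c2ccc(O)c(O)c2)oc2cc(O)cc(O)c12 | starting material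
14 | 7-(benzyloxy)-2-[3,4-bis(benzyloxy)phenyl]-5-hydroxy-4H-chromen-4-one | O=c1cc(-c2ccc(OCc3ccccc3)c(OCc3ccccc3)c2)oc2cc(OCc3ccccc3)cc(O)c12 | intermediate
15 | 7-(benzyloxy)-2-[3,4-bis(benzyloxy)phenyl]-5-hydroxy-6-iodo-4H-chromen-4-one | O=c1cc(-c2ccc(OCc3ccccc3)c(OCc3ccccc3)c2)oc2cc(OCc3ccccc3)c(I)c(O)c12 | intermediate
16 | 5,7-bis(benzyloxy)-2-[3,4-bis(benzyloxy)phenyl]-6-iodo-4H-chromen-4-one | O=c1cc(-c2ccc(OCc3ccccc3)c(OCc3ccccc3)c2)oc2cc(OCc3ccccc3)c(I)c(OCc3ccccc3)c12 | intermediate
17 | {5,7-bis(benzyloxy)-2-[3,4-bis(benzyloxy)phenyl]-4-oxo-4H-chromen-6-yl}magnesium chloride | O=c1cc(-c2ccc(OCc3ccccc3)c(OCc3ccccc3)c2)oc2cc(OCc3ccccc3)c([Mg]Cl)c(OCc3ccccc3)c12 | intermediate (not isolated)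
18 | 5,7-bis(benzyloxy)-6-{[(1R,2S)-2-(benzyloxy)-2,6,6-trimethylcyclohexyl](hydroxy)methyl}-2-[3,4-bis(benzyloxy)phenyl]-4H-chromen-4-one (both carbinol epimers) | CC1(C)CCC[C@](C)(OCc2ccccc2)[C@H]1C(O)c1c(OCc2ccccc2)cc2oc(-c3ccc(OCc4ccccc4)c(OCc4ccccc4)c3)cc(=O)c2c1OCc1ccccc1 | intermediate
19 | 2-(3,4-dihydroxyphenyl)-5,7-dihydroxy-6-{[(1S,2S)-2-hydroxy-2,6,6-trimethylcyclohexyl]methyl}-4H-chromen-4-one | CC1(C)CCC[C@](C)(O)[C@H]1Cc1c(O)cc2oc(-c3ccc(O)c(O)c3)cc(=O)c2c1O | target

**Step count.** Total: 14 steps. Longest linear sequence: 11 steps (steps 1–9, 13, 14).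

**Steps most likely to fail**

1. Step 9. The aluminium alkoxide may displace the mesylate directly from the minor diaxial conformer (epoxide closure), or ethyl transfer from aluminium to the new aldehyde may compete, so that the 1,2-shift does not dominate. The fallback sets out from 6 and returns at 12, and uses the diastereomer in which alkoxide and mesylate are on the same face, so that epoxide closure is impossible. Alcohol 6 is epoxidised on the hydroxyl face (VO(acac)2, t-BuOOH) to the cis-epoxy alcohol F1, which is mesylated to the epoxy mesylate F2. Acid-catalysed benzyl alcoholysis (BnOH, CSA) opens the epoxide at the tertiary carbon with inversion to the cis-hydroxy mesylate F3, the C2 epimer of 10. Alkoxide-driven ring contraction of F3 (KHMDS, 1 equiv, THF, −78 °C) should give 12 by the same inversion/retention course; hydride shift is the path to be watched there.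

2. Step 13. Addition of the di-ortho-substituted arylmagnesium to the neopentyl-type aldehyde may be slow, so that the organometallic attacks the pyranone of a second flavone molecule or is protonated. The fallback sets out from 12 and returns at 19. Aldehyde 12 is reduced (NaBH4) to the primary alcohol F4 and converted (I2, PPh3, imidazole) into the iodide F5. F5 is lithiated (t-BuLi, −78 °C), trapped with B-methoxy-9-BBN and coupled with 16 in a B-alkyl Suzuki–Miyaura reaction (PdCl2(dppf), AsPh3, Cs2CO3, DMF/H2O) to the deoxy coupling product F6. Hydrogenolysis of F6 as in step 14 gives 19.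

3. Step 14. O-Debenzylation should be fast, but hydrogenolysis of the benzylic C–OH bond may stall, and forcing conditions may start to saturate the C2–C3 double bond of the chromone. The fallback sets out from 18 and returns at 19. Ionic deoxygenation of 18 (Et3SiH, TFA, CH2Cl2, −40 °C), in which the benzylic cation is stabilised by three ring oxygens, gives the pentabenzyl ether F7. Mild hydrogenolysis (H2, Pd/C) of its five benzyl ethers gives 19.

**Further compounds**
F1 | step 9 | (1S)-cis-2,3-epoxy-3,7,7-trimethylcycloheptan-1-ol (epoxide oxygen cis to OH) | CC1(C)CCC[C@@]2(C)O[C@H]2[C@H]1O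
F2 | step 9 | methanesulfonate of F1 | CC1(C)CCC[C@@]2(C)O[C@H]2[C@H]1OS(C)(=O)=O
F3 | step 9 | (1S,2S,3S)-3-(benzyloxy)-2-hydroxy-3,7,7-trimethylcycloheptyl methanesulfonate | CC1(C)CCC[C@](C)(OCc2ccccc2)[C@@H](O)[C@H]1OS(C)(=O)=O
F4 | step 13 | [(1R,2S)-2-(benzyloxy)-2,6,6-trimethylcyclohexyl]methanol | CC1(C)CCC[C@](C)(OCc2ccccc2)[C@H]1CO
F5 | step 13 | benzyl (1S,2S)-2-(iodomethyl)-1,3,3-trimethylcyclohexyl ether | CC1(C)CCC[C@](C)(OCc2ccccc2)[C@H]1CI
F6 | step 13 | 5,7-bis(benzyloxy)-6-{[(1S,2S)-2-(benzyloxy)-2,6,6-trimethylcyclohexyl]methyl}-2-[3,4-bis(benzyloxy)phenyl]-4H-chromen-4-one | CC1(C)CCC[C@](C)(OCc2ccccc2)[C@H]1Cc1c(OCc2ccccc2)cc2oc(-c3ccc(OCc4ccccc4)c(OCc4ccccc4)c3)cc(=O)c2c1OCc1ccccc1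
F7 | step 14 | 5,7-bis(benzyloxy)-6-{[(1S,2S)-2-(benzyloxy)-2,6,6-trimethylcyclohexyl]methyl}-2-[3,4-bis(benzyloxy)phenyl]-4H-chromen-4-one (same structure as F6) | CC1(C)CCC[C@](C)(OCc2ccccc2)[C@H]1Cc1c(OCc2ccccc2)cc2oc(-c3ccc(OCc4ccccc4)c(OCc4ccccc4)c3)cc(=O)c2c1OCc1ccccc1
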